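## Retrosynthetic overview
1. The target (8) ⇒ C2-symmetric diketone 7. The only unsymmetrical element, the 3R-OH, is set last by reagent-controlled mono-reduction of one of two homotopic ketones.
2. 7 ⇒ bis(exo-methylene) tetracyclic diol 5, by oxidation and an exo → tetrasubstituted C=C shift.
3. Key disconnection: all four rings of 5 ⇒ acyclic tetraepoxy bis(allylsilane) 3. At each end the oxepane C–O bond forms first (epoxonium ion), then the cyclohexane C–C bond (allylsilane), and both ends react in the same operation.
4. 3 ⇒ 2 × diepoxy-β-farnesene 2 + Me3Si–SiMe3. A Pd tail-to-tail dimerisation–double silylation makes the central CH2–CH2 bond and both allylsilanes at once.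
5. 2 ⇒ (E)-β-farnesene 1. The Shi epoxidation sets every ring-fusion stereocentre.

Assumption: CIP analysis of the given SMILES gives (3R,5aS,9aS) for the hydroxy half and (5aS,9aS) for the keto half (1-benzoxepine numbering), i.e. trans-fused, homochiral halves with OH cis to the angular methyl; comments use squalene-type numbering (C2/C3 and C6/C7 epoxide carbons, C10=C11 central alkene, C12–C13 central bond).

## Route

Step 1
Reactants: 1 (E)-β-farnesene
Product: 2 (6S,7S,10S)-6,7:10,11-diepoxy-7,11-dimethyl-3-methylidenedodec-1-ene
Conditions: ent-Shi ketone (L-fructose-derived, 30 mol %), Oxone, K2CO3, Bu4NHSO4 (cat.), Na2B4O7/Na2EDTA buffer, MeCN–DMM–H2O, 0 °C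
Reagents that add atoms: Oxone (active part potassium peroxymonosulfate), [K+].[O-]S(=O)(=O)OO
Why: Shi asymmetric epoxidation: the electrophilic chiral dioxirane oxidises only the two electron-rich trisubstituted alkenes (the vinyl/1,1-disubstituted diene is much slower), and the enantiomer of the usual D-fructose ketone (which gives R,R) delivers oxygen through the spiro transition state to give the 6S,7S and 10S epoxides.

Step 2
Reactants: 2 (6S,7S,10S)-6,7:10,11-diepoxy-7,11-dimethyl-3-methylidenedodec-1-ene (2 equiv)
Product: 3 (3S,6S,7S,18S,19S,22S)-2,3:6,7:18,19:22,23-tetraepoxysqualene carrying Me3Si on each of the C10- and C15-methyl carbons (C10=C11/C14=C15 geometry not controlled)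
Conditions: Me3SiSiMe3 (0.5 equiv), Pd(dba)2 (5 mol %), DMF, rt to 40 °C
Reagents that add atoms: hexamethyldisilane, C[Si](C)(C)[Si](C)(C)C
Why: Pd(0)-catalysed dimerisation–double silylation of a 1,3-diene with a disilane: two dienes couple at their unhindered vinyl termini (tail-to-tail, as in Pd telomerisation of isoprene-type dienes) to a bis-π-allyl palladium that takes up the two silyl groups at the outer CH2 termini, while isolated trisubstituted epoxides are inert to Pd(0), no stereocentre is made and the alkene geometry is erased later.

Step 3
Reactants: 3 tetraepoxy bis(allylsilane)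
Product: 5 1,2-bis[(3S,5aS,9aS)-3-hydroxy-2,2,5a-trimethyl-7-methylidenedecahydro-1-benzoxepin-6-yl]ethane, via tetracyclic bis(trimethylsilyl) ether 4 (not isolated)
Conditions: TMSOTf (0.3 equiv), 2,6-di-tert-butyl-4-methylpyridine (0.5 equiv), CH2Cl2, −78 °C; then K2CO3, MeOH, rt
Reagents that add atoms: none
Why: Proposed new method: silylation of each terminal epoxide lets the neighbouring 6,7-epoxide oxygen attack tertiary C2 (endo) to give a bicyclic epoxonium ion, which the tethered allylsilane opens at tertiary C6 with inversion through a chair (intramolecular Hosomi–Sakurai), so C3–O and C7–O keep the Shi configuration and C6 is inverted (trans-fused, 3S,5aS,9aS), while immediate loss of Me3Si+ from the β-silyl cation regenerates TMSOTf, fixes the exocyclic alkene and leaves no long-lived C10 cation for the other central alkene to attack; the closest known reaction types are the TMSOTf-promoted tandem oxa-/carbacyclisation of 1,5-diepoxides ending in allylsilanes and the two-directional epoxide/allylsilane tetracyclisation of C2-symmetric bis-epoxides, merged here so that four rings form in one operation.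

Step 4
Reactants: 5 tetracyclic bis(exo-methylene) diol
Product: 6 1,2-bis[(5aS,9aS)-2,2,5a-trimethyl-7-methylidene-3-oxodecahydro-1-benzoxepin-6-yl]ethane
Conditions: Dess–Martin periodinane (2.5 equiv), CH2Cl2, rt
Reagents that add atoms: none
Why: Dess–Martin oxidation takes both hindered secondary carbinols to ketones under near-neutral conditions that leave the exocyclic alkenes and ring ethers alone, and it removes the cascade-derived 3S centres, which have the wrong configuration for the target.

Step 5
Reactants: 6 bis(exo-methylene) diketone
Product: 7 1,2-bis[(5aS,9aS)-2,2,5a,7-tetramethyl-3-oxo-2,3,4,5,5a,8,9,9a-octahydro-1-benzoxepin-6-yl]ethane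
Conditions: p-TsOH·H2O (20 mol %), toluene, 60 °C, stopped when 1H NMR shows full exo → tetrasubstituted conversion
Reagents that add atoms: none
Why: Acid-catalysed alkene isomerisation (reversible protonation to the tertiary C10 cation) funnels the exocyclic alkenes and any C11 epimers into the thermodynamically preferred tetrasubstituted C10=C11 alkene next to the quaternary carbon, the same shift as α-onocerin → β-onocerin, while the adjacent carbonyl disfavours ionisation of the tertiary ring C–O bond and C6/C7 are not touched.

Step 6
Reactants: 7 C2-symmetric diketone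
Product: 8 target
Conditions: (S)-Me-CBS (0.3 equiv), catecholborane (1.0 equiv, slow addition), toluene, −40 °C; aqueous work-up; recovered 7 recycled, over-reduced diol re-oxidised as in step 4
Reagents that add atoms: none
Why: Corey–Bakshi–Shibata reduction: the two carbonyls of 7 are homotopic, so mono-reduction gives a single compound (statistical, about 50 % at best per pass), and the (S)-oxazaborolidine treats the quaternary C(CH3)2O carbon as the large group and delivers hydride to give the 3R carbinol (OH cis to the angular methyl, also the face expected from substrate control by analogy with 4,4-dimethyl-3-ketones), while catecholborane at low temperature does not hydroborate the tetrasubstituted alkenes.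

## Compound list
1 | (E)-β-farnesene, (6E)-7,11-dimethyl-3-methylidenedodeca-1,6,10-triene | C=CC(=C)CC/C=C(\C)CCC=C(C)C | starting material
2 | (6S,7S,10S)-6,7:10,11-diepoxy-7,11-dimethyl-3-methylidenedodec-1-ene | C=CC(=C)CC[C@@H]1O[C@@]1(C)CC[C@@H]1OC1(C)C | intermediate
3 | (3S,6S,7S,18S,19S,22S)-tetraepoxysqualene with Me3Si on the C10- and C15-methyl carbons (central C=C geometry undefined) | C[Si](C)(C)CC(CC[C@@H]1O[C@@]1(C)CC[C@@H]1OC1(C)C)=CCCC=C(C[Si](C)(C)C)CC[C@@H]1O[C@@]1(C)CC[C@@H]1OC1(C)C | intermediate
4 | bis(trimethylsilyl) ether of 5 (bridge-bearing ring CH: configuration undefined, erased in step 5) | C=C1CC[C@@H]2OC(C)(C)[C@@H](O[Si](C)(C)C)CC[C@@]2(C)C1CCC1C(=C)CC[C@@H]2OC(C)(C)[C@@H](O[Si](C)(C)C)CC[C@@]12C | intermediate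
5 | 1,2-bis[(3S,5aS,9aS)-3-hydroxy-2,2,5a-trimethyl-7-methylidenedecahydro-1-benzoxepin-6-yl]ethane (C6 of each unit undefined) | C=C1CC[C@@H]2OC(C)(C)[C@@H](O)CC[C@@]2(C)C1CCC1C(=C)CC[C@@H]2OC(C)(C)[C@@H](O)CC[C@@]12C | intermediate
6 | 1,2-bis[(5aS,9aS)-2,2,5a-trimethyl-7-methylidene-3-oxodecahydro-1-benzoxepin-6-yl]ethane (C6 of each unit undefined) | C=C1CC[C@@H]2OC(C)(C)C(=O)CC[C@@]2(C)C1CCC1C(=C)CC[C@@H]2OC(C)(C)C(=O)CC[C@@]12C | intermediate
7 | 1,2-bis[(5aS,9aS)-2,2,5a,7-tetramethyl-3-oxo-2,3,4,5,5a,8,9,9a-octahydro-1-benzoxepin-6-yl]ethane | CC1=C(CCC2=C(C)CC[C@@H]3OC(C)(C)C(=O)CC[C@@]23C)[C@]2(C)CCC(=O)C(C)(C)O[C@H]2CC1 | intermediate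
8 | target | CC1=C(CCC2=C(C)CC[C@@H]3OC(C)(C)[C@H](O)CC[C@@]23C)[C@]2(C)CCC(=O)C(C)(C)O[C@H]2CC1 | target

Total step count: 6. Longest linear sequence: 6 steps (1 → 8).

## Steps most likely to fail

**Step 3 (four-ring cascade).**
- Failure modes: exo-mode oxacyclisation to a smaller cyclic ether, hydride-shift rearrangement of the terminal epoxides to ketones, protodesilylation, or clean reaction at one end only.
- Fallback: separate the C–C from the C–O ring closures, setting out from 3.
- A short exposure to BF3·OEt2 in CH2Cl2 at −95 °C should open only the internal epoxides. These have anchimeric help from the strongly nucleophilic allylsilanes.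
- This gives the bicarbocyclic bis(epoxy alcohol) F2, with C7–OH free and the terminal epoxides intact.
- A separate acid-catalysed (CSA, CH2Cl2) double 7-endo hydroxy-epoxide closure at the tertiary C2 then forms both oxepanes. It has the same stereochemical outcome and returns to the route at 5.

**Step 2 (dimerisation–double silylation on a bulky, epoxide-bearing 2-alkyl diene).**
- Failure modes: the sluggish Si–Si reagent, the wrong dimer regiochemistry, or the 1:1 adduct.
- Fallback: change the bond construction, setting out from 2.
- The Pd/disilane system is steered on purpose to the 1:1 manifold (phosphite ligand, toluene) to give the monomeric 1,4-bis(trimethylsilyl) diepoxide F1.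
- The central C4 unit is then brought in as 1,5-hexadiene (0.5 equiv) by double cross-metathesis (Hoveyda–Grubbs II). This exchanges the =CH–CH2SiMe3 end of each F1 for one end of the diene.
- The sequence returns to the route at 3. Alkene geometry again does not matter.

**Step 5 (exo → tetrasubstituted shift).**
- Failure modes: the C10 cation may be attacked by the alkene of the other half (γ-onocerin-type pentacyclisation). It may also undergo a hydride/methyl shift from the neighbouring quaternary carbon, or stall at the trisubstituted isomer.
- Fallback: separate protonation from deprotonation, setting out from 6.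
- Dry HCl in Et2O–CH2Cl2 at −20 °C adds in the Markovnikov sense, and chloride traps each cation at once to give the bis(tertiary chloride) diketone F3.
- Dehydrochlorination under basic, non-acidic conditions (Li2CO3, LiBr, DMF, 100 °C) gives the Saytzeff alkene and returns to the route at 7.

## Further compounds
F1 | step 2 | (S,S,S)-diepoxy monomer Me3SiCH2–C(R)=CH–CH2SiMe3, the 1,4-disilylation product of 2 | C[Si](C)(C)CC=C(C[Si](C)(C)C)CC[C@@H]1O[C@@]1(C)CC[C@@H]1OC1(C)C
F2 | step 3 | bicarbocyclic bis(epoxy alcohol), two exo-methylene cyclohexanols each carrying a 2-[(S)-3,3-dimethyloxiranyl]ethyl chain | C=C1CC[C@H](O)[C@@](C)(CC[C@@H]2OC2(C)C)C1CCC1C(=C)CC[C@H](O)[C@@]1(C)CC[C@@H]1OC1(C)C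
F3 | step 5 | bis(tertiary chloride) diketone, the HCl adduct of 6 | CC1(Cl)CC[C@@H]2OC(C)(C)C(=O)CC[C@@]2(C)C1CCC1C(C)(Cl)CC[C@@H]2OC(C)(C)C(=O)CC[C@@]12C
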